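The dihydrofuran ring O1–C2–C3–C3a–C7a is not closed directly but obtained from the pyranone ring of a (2S)-flavanone by iodine(III)-mediated oxidative ring contraction. In one operation the arene carbon C4a migrates from the carbonyl carbon C4 to C3: this forms the C3–C3a bond, turns C4 into the exocyclic ester that later becomes the CH2OH branch on C3, and sets C3 trans to the untouched C2 aryl stereocentre. The feature exploited is thus the one-carbon branch on C3 next to the benzylic O1–C2 centre. The precursor, 6-bromo-8-methoxyflavanone 9, comes from asymmetric conjugate arylation of a chromone; its bromide later takes the propanoate chain by Heck reaction.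

Key step: step 6

Assumption: the chromone is taken to follow the facial model of 3-substituted cyclohexenones with Pd/t-BuPyOx, so that the (R)-ligand should lead to the (2S)-flavanone; if the sense proves opposite, the (S)-ligand is used in step 5 with no other change.

Step 1
Reactants: 1 1-(2-hydroxy-3-methoxyphenyl)ethan-1-one
Product: 2 1-(5-bromo-2-hydroxy-3-methoxyphenyl)ethan-1-one
Conditions: NBS (1.05 equiv), MeCN, 0 °C to rt
Reagents that add atoms: N-bromosuccinimide, O=C1CCC(=O)N1Br
Why: Electrophilic aromatic bromination goes para to the free phenol (C5), both ortho positions being occupied, and NBS in MeCN should avoid α-bromination of the ketone.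

Step 2
Reactants: 2 1-(5-bromo-2-hydroxy-3-methoxyphenyl)ethan-1-one
Product: 4 6-bromo-8-methoxy-4H-chromen-4-one, via enaminone 3 (not isolated)
Conditions: Me2NCH(OMe)2, toluene, 110 °C; concentrate; then conc. HCl, CH2Cl2, 40 °C
Reagents that add atoms: N,N-dimethylformamide dimethyl acetal, COC(OC)N(C)C
Why: Condensation of the methyl ketone with the amide acetal gives the enaminone, and acid then promotes conjugate addition of the phenol and loss of dimethylamine (addition–elimination), the standard enaminone route to chromones.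

Step 3
Reactants: 5 4-bromo-2,6-dimethoxyphenol
Product: 6 2-(benzyloxy)-5-bromo-1,3-dimethoxybenzene
Conditions: BnBr, K2CO3, DMF, 60 °C
Reagents that add atoms: benzyl bromide, BrCc1ccccc1
Why: Williamson ether synthesis on the phenoxide; the benzyl group masks the phenol against the later iodine(III) oxidation and is removed in the final hydrogenation.

Step 4
Reactants: 6 2-(benzyloxy)-5-bromo-1,3-dimethoxybenzene
Product: 8 [4-(benzyloxy)-3,5-dimethoxyphenyl]boronic acid, via aryllithium 7 (not isolated)
Conditions: n-BuLi, THF, −78 °C; B(OiPr)3, −78 °C to rt; then 1 M aq. HCl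
Reagents that add atoms: triisopropyl borate, CC(C)OB(OC(C)C)OC(C)C; water, O
Why: Bromine–lithium exchange at −78 °C is faster than benzylic or ring deprotonation, and borylation of the aryllithium followed by hydrolysis gives the boronic acid.

Step 5
Reactants: 4 6-bromo-8-methoxy-4H-chromen-4-one; 8 [4-(benzyloxy)-3,5-dimethoxyphenyl]boronic acid
Product: 9 (2S)-2-[4-(benzyloxy)-3,5-dimethoxyphenyl]-6-bromo-8-methoxy-2,3-dihydro-4H-chromen-4-one
Conditions: Pd(OCOCF3)2 (5 mol %), (R)-4-tert-butyl-2-(pyridin-2-yl)-4,5-dihydrooxazole (6 mol %), NH4PF6 (30 mol %), H2O (5 equiv), ClCH2CH2Cl, 60 °C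
Reagents that add atoms: none
Why: Palladium(II)-catalysed asymmetric conjugate addition of an arylboronic acid to a chromone (transmetalation, insertion of C2=C3 into Ar–Pd, protonolysis of the palladium enolate by water); C2 is set in the insertion step by the tert-butyl group of the ligand, and because the cycle stays at Pd(II) the aryl bromide should remain untouched.

Step 6
Reactants: 9 (2S)-2-[4-(benzyloxy)-3,5-dimethoxyphenyl]-6-bromo-8-methoxy-2,3-dihydro-4H-chromen-4-one
Product: 11 methyl (2S,3S)-2-[4-(benzyloxy)-3,5-dimethoxyphenyl]-5-bromo-7-methoxy-2,3-dihydro-1-benzofuran-3-carboxylate (trans), via enol ether 10 (not isolated)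
Conditions: PhI(OAc)2 (1.2 equiv), conc. H2SO4 (cat.), HC(OMe)3, rt; aqueous work-up
Reagents that add atoms: trimethyl orthoformate, COC(OC)OC
Why: Acid-catalysed exchange with HC(OMe)3 turns the C4 ketone into enol ether 10, PhI(OAc)2 adds to C3 on the face anti to the C2 aryl group while methanol adds to C4, and the arene carbon C4a, antiperiplanar to the C3–I(III) bond of this ketal, shifts from C4 to C3 as PhI leaves; the dimethoxycarbenium ion left at C4 loses a methyl group to give the ester. The closest known reaction type is the iodine(III)- or thallium(III)-mediated oxidative 1,2-aryl shift of aryl ketones to 2-arylalkanoic esters, in its ring-contracting form established for flavanones. The five-membered ring O1–C2–C3–C3a–C7a (C3a is the former C4a) is closed by this suprafacial 1,2-shift through a bridged phenonium-type transition state, formally a 3-exo-tet attack of the ipso carbon on C3, so that the six-membered ring contracts by extrusion of C4. C2 is not involved and keeps its S configuration; the new centre C3 is set by substrate control, since iodination anti to the aryl group followed by migration with inversion places the ester trans to the aryl group (3S), which is also the thermodynamically preferred epimer. The step needs migration of C4a in preference to a shift of the C2 aryl group (isoflavone) and to elimination (flavone): the two methoxy groups on C4 supply the push for C4–C4a cleavage and the oxygen-substituted ring A is a good migrating group, while catalytic acid at room temperature should keep opening of the C2–O1 bond slow.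

Step 7
Reactants: 11 methyl (2S,3S)-2-[4-(benzyloxy)-3,5-dimethoxyphenyl]-5-bromo-7-methoxy-2,3-dihydro-1-benzofuran-3-carboxylate
Product: 12 [(2S,3R)-2-[4-(benzyloxy)-3,5-dimethoxyphenyl]-5-bromo-7-methoxy-2,3-dihydro-1-benzofuran-3-yl]methanol
Conditions: LiBH4 (2 equiv), THF, 0 °C to rt; then 0.5 M aq. HCl, 0 °C
Reagents that add atoms: none
Why: Hydride reduction of the methyl ester to the primary alcohol with a weakly basic borohydride that leaves the aryl bromide and benzyl ether alone and should not trigger β-elimination of the aryloxide; the geometry at C3 is unchanged (the descriptor changes to R only through the priority rules).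

Step 8
Reactants: 12 [(2S,3R)-2-[4-(benzyloxy)-3,5-dimethoxyphenyl]-5-bromo-7-methoxy-2,3-dihydro-1-benzofuran-3-yl]methanol; 13 methyl acrylate
Product: 14 methyl (2E)-3-[(2S,3R)-2-[4-(benzyloxy)-3,5-dimethoxyphenyl]-3-(hydroxymethyl)-7-methoxy-2,3-dihydro-1-benzofuran-5-yl]prop-2-enoate
Conditions: Pd(OAc)2 (5 mol %), P(o-tol)3 (10 mol %), Et3N, DMF, 100 °C
Reagents that add atoms: none
Why: Mizoroki–Heck reaction of the aryl bromide at the β-carbon of the acrylate, with syn β-hydride elimination giving the E-cinnamate; the free primary alcohol and both stereocentres (no longer acidic) should be unaffected.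

Step 9
Reactants: 14 methyl (2E)-3-[(2S,3R)-2-[4-(benzyloxy)-3,5-dimethoxyphenyl]-3-(hydroxymethyl)-7-methoxy-2,3-dihydro-1-benzofuran-5-yl]prop-2-enoate
Product: 15 methyl 3-[(2S,3R)-2-(4-hydroxy-3,5-dimethoxyphenyl)-3-(hydroxymethyl)-7-methoxy-2,3-dihydro-1-benzofuran-5-yl]propanoate
Conditions: H2 (1 atm), 10 % Pd/C, EtOAc/MeOH, rt
Reagents that add atoms: none
Why: Heterogeneous catalytic hydrogenation saturates the cinnamate double bond and hydrogenolyses the benzyl ether in one operation, under conditions mild enough that the cyclic benzylic C2–O1 ether should survive.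

Compound list
1 | 1-(2-hydroxy-3-methoxyphenyl)ethan-1-one | CC(=O)c1cccc(OC)c1O | starting material
2 | 1-(5-bromo-2-hydroxy-3-methoxyphenyl)ethan-1-one | CC(=O)c1cc(Br)cc(OC)c1O | intermediate
3 | (E)-1-(5-bromo-2-hydroxy-3-methoxyphenyl)-3-(dimethylamino)prop-2-en-1-one (enaminone, not isolated) | CN(C)/C=C/C(=O)c1cc(Br)cc(OC)c1O | intermediate
4 | 6-bromo-8-methoxy-4H-chromen-4-one | O=c1ccoc2c(OC)cc(Br)cc12 | intermediate
5 | 4-bromo-2,6-dimethoxyphenol | COc1cc(Br)cc(OC)c1O | starting material
6 | 2-(benzyloxy)-5-bromo-1,3-dimethoxybenzene | COc1cc(Br)cc(OC)c1OCc1ccccc1 | intermediate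
7 | [4-(benzyloxy)-3,5-dimethoxyphenyl]lithium (not isolated) | [Li]c1cc(OC)c(OCc2ccccc2)c(OC)c1 | intermediate
8 | [4-(benzyloxy)-3,5-dimethoxyphenyl]boronic acid | OB(O)c1cc(OC)c(OCc2ccccc2)c(OC)c1 | intermediate
9 | (2S)-2-[4-(benzyloxy)-3,5-dimethoxyphenyl]-6-bromo-8-methoxy-2,3-dihydro-4H-chromen-4-one | O=C1C[C@@H](c2cc(OC)c(OCc3ccccc3)c(OC)c2)Oc2c(OC)cc(Br)cc12 | intermediate
10 | (2S)-2-[4-(benzyloxy)-3,5-dimethoxyphenyl]-6-bromo-4,8-dimethoxy-2H-chromene (enol ether, not isolated) | COC1=C[C@@H](c2cc(OC)c(OCc3ccccc3)c(OC)c2)Oc2c(OC)cc(Br)cc12 | intermediate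
11 | methyl (2S,3S)-2-[4-(benzyloxy)-3,5-dimethoxyphenyl]-5-bromo-7-methoxy-2,3-dihydro-1-benzofuran-3-carboxylate (trans) | Brc1cc(OC)c2c(c1)[C@H](C(=O)OC)[C@@H](c1cc(OC)c(OCc3ccccc3)c(OC)c1)O2 | intermediate
12 | [(2S,3R)-2-[4-(benzyloxy)-3,5-dimethoxyphenyl]-5-bromo-7-methoxy-2,3-dihydro-1-benzofuran-3-yl]methanol (trans) | Brc1cc(OC)c2c(c1)[C@H](CO)[C@@H](c1cc(OC)c(OCc3ccccc3)c(OC)c1)O2 | intermediate
13 | methyl acrylate | C=CC(=O)OC | starting material
14 | methyl (2E)-3-[(2S,3R)-2-[4-(benzyloxy)-3,5-dimethoxyphenyl]-3-(hydroxymethyl)-7-methoxy-2,3-dihydro-1-benzofuran-5-yl]prop-2-enoate | COC(=O)/C=C/c1cc(OC)c2c(c1)[C@H](CO)[C@@H](c1cc(OC)c(OCc3ccccc3)c(OC)c1)O2 | intermediate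
15 | methyl 3-[(2S,3R)-2-(4-hydroxy-3,5-dimethoxyphenyl)-3-(hydroxymethyl)-7-methoxy-2,3-dihydro-1-benzofuran-5-yl]propanoate | COC(=O)CCc1cc(OC)c2c(c1)[C@H](CO)[C@@H](c1cc(OC)c(O)c(OC)c1)O2 | target

Total step count: 9
Longest linear sequence: 7 steps (steps 1, 2, 5, 6, 7, 8, 9; the branch 3, 4, 5–9 is equally long)

Steps most likely to fail

1. Step 6 (key step). The oxidation may take other courses: shift of the C2 aryl group to C3 (isoflavone formation), elimination to the flavone, oxidation of the trialkoxyphenyl ring, or acid-induced reversible opening of the pyranone ring with erosion of the C2 configuration. The fallback sets out from 9 and comes back at 12, bypassing 11; it removes the ketone before the oxidation. Reduction of 9 with NaBH4 (MeOH/THF, 0 °C) should give the cis-flavan-4-ol F1. Dehydration with Burgess reagent (THF, 50 °C) should give the 2H-chromene F2. Treatment with [hydroxy(tosyloxy)iodo]benzene in MeOH/HC(OMe)3 should then give the ring-contracted trans dimethyl acetal F3, by anti iodo(III)-methoxylation of the C3=C4 bond followed by the same C4a shift (the iodine(III) ring contraction known for 1,2-dihydronaphthalenes). Mild aqueous acid should release the aldehyde F4, and NaBH4 should reduce it to 12.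

2. Step 5. Transmetalation and insertion may be slow with this electron-rich boronic acid (protodeboronation competing), the aryl bromide may be consumed by adventitious Pd(0), or the facial selectivity may be insufficient. The fallback sets out from 2 and comes back at 9. Claisen–Schmidt condensation of 2 with purchased 4-(benzyloxy)-3,5-dimethoxybenzaldehyde F5 (KOH, EtOH, rt) should give the 2'-hydroxychalcone F6. Oxa-Michael cyclisation (NaOAc, EtOH, reflux) should give the racemic flavanone F7. Kinetic resolution by asymmetric transfer hydrogenation [RuCl(p-cymene)((R,R)-TsDPEN), HCO2H/Et3N, stopped near half conversion] should reduce the (2R)-enantiomer faster, to the (2R,4R)-cis-flavan-4-ol F8, leaving (S)-9 to be separated by chromatography.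

3. Step 8. Oxidative addition into the electron-rich aryl bromide may be slow at the temperature required, with decomposition of the catalyst to palladium black and polymerisation of the acrylate. The fallback sets out from 12 and comes back at 15, bypassing 14. Negishi coupling of 12 with (3-methoxy-3-oxopropyl)zinc bromide F9 (generated from methyl 3-bromopropanoate and activated zinc, used in excess because of the free hydroxyl; Pd(OAc)2/SPhos, THF, 50 °C) should install the saturated chain directly and give the benzyl-protected ester F10. Hydrogenolysis of its benzyl ether (H2, Pd/C, EtOAc/MeOH) should give 15.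

Further compounds
F1 | step 6 | (2S,4S)-2-[4-(benzyloxy)-3,5-dimethoxyphenyl]-6-bromo-8-methoxy-3,4-dihydro-2H-chromen-4-ol (cis) | O[C@H]1C[C@@H](c2cc(OC)c(OCc3ccccc3)c(OC)c2)Oc2c(OC)cc(Br)cc12
F2 | step 6 | (2S)-2-[4-(benzyloxy)-3,5-dimethoxyphenyl]-6-bromo-8-methoxy-2H-chromene | C1=C[C@@H](c2cc(OC)c(OCc3ccccc3)c(OC)c2)Oc2c(OC)cc(Br)cc12
F3 | step 6 | (2S,3S)-2-[4-(benzyloxy)-3,5-dimethoxyphenyl]-5-bromo-3-(dimethoxymethyl)-7-methoxy-2,3-dihydro-1-benzofuran (trans) | Brc1cc(OC)c2c(c1)[C@H](C(OC)OC)[C@@H](c1cc(OC)c(OCc3ccccc3)c(OC)c1)O2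
F4 | step 6 | (2S,3S)-2-[4-(benzyloxy)-3,5-dimethoxyphenyl]-5-bromo-7-methoxy-2,3-dihydro-1-benzofuran-3-carbaldehyde (trans) | Brc1cc(OC)c2c(c1)[C@H](C=O)[C@@H](c1cc(OC)c(OCc3ccccc3)c(OC)c1)O2
F5 | step 5 | 4-(benzyloxy)-3,5-dimethoxybenzaldehyde (purchased) | O=Cc1cc(OC)c(OCc2ccccc2)c(OC)c1
F6 | step 5 | (E)-3-[4-(benzyloxy)-3,5-dimethoxyphenyl]-1-(5-bromo-2-hydroxy-3-methoxyphenyl)prop-2-en-1-one | O=C(/C=C/c1cc(OC)c(OCc2ccccc2)c(OC)c1)c1cc(Br)cc(OC)c1O
F7 | step 5 | rac-2-[4-(benzyloxy)-3,5-dimethoxyphenyl]-6-bromo-8-methoxy-2,3-dihydro-4H-chromen-4-one | O=C1CC(c2cc(OC)c(OCc3ccccc3)c(OC)c2)Oc2c(OC)cc(Br)cc12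
F8 | step 5 | (2R,4R)-2-[4-(benzyloxy)-3,5-dimethoxyphenyl]-6-bromo-8-methoxy-3,4-dihydro-2H-chromen-4-ol (cis) | O[C@@H]1C[C@H](c2cc(OC)c(OCc3ccccc3)c(OC)c2)Oc2c(OC)cc(Br)cc12
F9 | step 8 | (3-methoxy-3-oxopropyl)zinc bromide | COC(=O)CC[Zn]Br
F10 | step 8 | methyl 3-[(2S,3R)-2-[4-(benzyloxy)-3,5-dimethoxyphenyl]-3-(hydroxymethyl)-7-methoxy-2,3-dihydro-1-benzofuran-5-yl]propanoate | COC(=O)CCc1cc(OC)c2c(c1)[C@H](CO)[C@@H](c1cc(OC)c(OCc3ccccc3)c(OC)c1)O2
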